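The readings are simulated for substances that don't exist, noise included.

The trap in this flask is to read a straight rise of product as a steady rate and carry that line past the end of the feed.

the same everywhere: substrate 0.50 M (fed, over 15 min)
- north-east: reagent 2.1 M; temperature −28 °C; run made earlier; the fed solution adds 0.25 times the starting volume
- north: reagent 2.1 M; temperature 0 °C; run made earlier; the fed solution adds 0.25 times the starting volume
- oak: reagent 1.50 M; at −40 °C throughout; the fed solution adds 0.25 times the starting volume; time 50 min
- alder: reagent 1.50 M; at −40 °C until 5.0 min, from then on at 10 °C; the fed solution adds 0.25 times the starting volume; time 15 min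

north-east run (percent of the substrate charged)

| time / min | product / % |
|---|---|
| 0.667 | 0 |
| 2.00 | 1.0 |
| 4.00 | 2.5 |
| 6.00 | 4.1 |
| 8.00 | 5.6 |

north run (percent of the substrate charged)

| time / s | product / % |
|---|---|
| 12.0 | 0.1 |
| 30.0 | 0 |
| 60.0 | 0.8 |
| 80.0 | 1.8 |
| 120 | 2.9 |

(standard deviation of a reading: 0.5 percentage points)

- amounts are per litre of the starting volume; all of the dose is in the solution fed
- what may be going on: substrate <-> intermediate + leaving ligand; reagent + intermediate -> product
- percentages count the whole charge, also what has not yet gone in

* which of the two ends with the higher amount of product, in percent of the substrate charged ("neither" if they lie within 2 percentage points) (oak / alder / neither)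
* product at the end, in percent of the substrate charged, oak
* product at the end, in percent of the substrate charged, alder

Start with the main step alone: if substrate simply fell apart and reagent caught each intermediate, product would follow the substrate fed, so in the north-east run, from 2.00 min to 8.00 min, a time ratio of 4.00, it should rise by that ratio squared, 16.0, yet it rose by 5.60. Now add the return: suppose leaving ligand takes intermediate back and the first step keeps up both ways (a pre-equilibrium), so that c(intermediate) is a constant times c(substrate)/c(leaving ligand) and each product made slows the next. Then the square of c(leaving ligand) climbs at 2·g·c(reagent)·c(substrate), where g, the release constant, is that constant times the rate constant of the reagent step, and with amounts per litre of starting volume the dilution cancels. While c(substrate) grows with time during the feed, ligand rises straight, and the slope squared equals g·c(reagent)·(feed rate).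

The last readings give slopes of 0.00350 M/min at −28 °C and 0.00725 M/min at 0 °C, hence readings of g of 1.75 × 10⁻⁴ /min and 7.51 × 10⁻⁴ /min. Spacing ln g evenly per degree, I take the release constant at −40 °C as 9.37 × 10⁻⁵ /min and at 10 °C as 0.00126 /min.

In oak, ligand, counted per litre of starting volume, reaches 0.0325 M at the end of the feed; after that c(substrate) stops growing, so the square climbs evenly and the line bends, to 0.0773 M. The correction is small: take substrate and reagent down by the mean ligand, and my oak figure is 14.5%. In alder, on the same count, ligand stands at 0.0108 M at the change, and the warm g over a mean fed substrate of 0.333 M gives 0.113 M, corrected to 20.0%. I count ligand as product, and I put alder ahead.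

The forecast names alder, with 15% (12% to 19%) for oak and 23% (17% to 31%) for alder, holding that “released ligand must be retarding the reaction”.

The flask gives 13.6% for oak and 17.7% for alder, so alder ends higher.

    substrate ⇌ intermediate + leaving ligand, settled at all times (K = 2.50 × 10⁻⁴ M, ΔH = −23.0 kJ/mol)
    reagent + intermediate → product (k = 0.364 /M/min, Ea = 49.0 kJ/mol)
    (constants at −40 °C)

Part of what holds oak at 13.6% is the time it is given: substrate still stands at 86.0% of the charge at 50.0 min, and the same flask left until 500 min reaches 41.3%, a gain of 28 percentage points. The same g carries to the neighbour of oak with 2.5 M of reagent: ligand goes with the root of reagent, substrate and time held, so my oak figure becomes 18.8%, and that flask ended at 17.6%.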